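## Structural features

The target is a 2,3,4,5-tetrahydro-1-benzoxepine: a benzene ring (C5a to C9a) fused to a seven-membered cyclic ether (O1, C2, C3, C4, C5). The arene is pentasubstituted: O1 on C9a, free hydroxyls on C7 and C9, a methyl group on C8, hydrogen only on C6, and C5a bonded to C5, an sp2 carbon carrying an exocyclic methylene group. Two stereocentres, C2 (S) and C4 (R), stand in a 1,3-relationship across the C3 methylene with their oxygens syn; C2 bears a 2-hydroxypropan-2-yl group and C4 an angelate [(Z)-2-methylbut-2-enoate] ester. The fragile groups are the angelate (Z to E drift to the tiglate under base, heat or nucleophilic catalysis), the C4 ester, which is allylic to the styrene-type C5 methylene (acid can protonate the alkene or ionise C4–O), the electron-rich resorcinol-type ring and the tertiary alcohol. The real difficulty is twofold. First, a seven-membered aryl alkyl ether must be closed at C9a, which is flanked by the C9 oxygen and by C5a, using a hindered secondary alcohol. Second, three hydroxyls (C2, C4 and the tertiary one) must be told apart inside a syn-1,3-diol. The key step exploits the fact that, without O1, C5a/C6–C9a is a 3,5-dioxygenated 4-methylphenyl unit with a mirror plane through C5a and C8, so that C6 and C9a are one and the same position: a single bromination of the symmetric benzoic acid marks C9a for the O1–C9a bond, and the carboxyl carbon becomes C5.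

## Logic of the disconnections

Positions carry benzoxepine numbers throughout, also in open-chain compounds.

21 ⇒ 20. The two aryl O–Si bonds at C7 and C9 are the last to be broken. Buffered fluoride at 0 °C is the mildest final operation possible next to an angelate and an allylic ester, and it lets every earlier step run on an arene without free phenols. The forward step must avoid any base strong enough to isomerise or cleave the ester.

20 ⇒ 17 + 18. The acyl–O bond at C4 is cut so that the labile Z-alkene enters late and intact as the commercial acid 18. This leaves 17, which has no alkene-geometry problem. The forward step must acylate a hindered allylic secondary hydroxyl without Z to E isomerisation, selectively beside a free tertiary hydroxyl.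

17 ⇒ 16. The two alkyl O–Si bonds (C4–O and the tertiary oxygen) are cut; these caps exist only to steer the ring closure. The demand is an acid mild enough to spare the aryl silyl ethers and the C5 methylene.

16 ⇒ 15. The O1–C9a bond is cut. This opens the seven-membered ring to an acyclic aryl bromide that already holds both stereocentres and whose arene derives from a symmetric acid. The forward step needs C–O reductive elimination to beat β-hydride elimination, and only the C2 oxygen may react. The protecting-group pattern of 15 is chosen for this: alkyl triethylsilyl ethers (removable later by weak acid) on C4-O and on the tertiary oxygen, aryl triisopropylsilyl ethers (stable to carbonate at 80 °C) on the phenols, and a non-polar medium with an insoluble base so that silyl shifts towards C2-O are not promoted.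

15 ⇒ 14 ⇒ 12. The C4 O–Si bond and the C2–H bond are cut. C2 is derived from C4 by a hydroxyl-directed 1,3-syn reduction, which removes one stereocentre from the problem. The demands are high syn selectivity in the reduction and site-selective silylation of the allylic C4 hydroxyl in the presence of the neopentyl-like C2 hydroxyl.

12 ⇒ 7 + 9. The C3–C4 bond is cut along the aldol retron. This gives two achiral fragments, and 9 can enolise on one side only. The forward step must be reagent-controlled for Re-face attack on the aldehyde and must add 1,2 to the enal.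

7 ⇒ 6 ⇒ 5 ⇒ 4. The formyl C=O (an allylic C–H oxidation), the C=C bond (a dehydration) and two C–CH3 bonds (addition to an ester) are cut in turn. This traces C5 back to a benzoate carbon. The demands are chemoselective oxidation of the single allylic methyl group and prompt use of the reactive enal.

4 ⇒ 3 ⇒ 2 ⇒ 1. The two aryl O–Si bonds, the C9a–Br bond and the ester O–CH3 bond are cut, arriving at the symmetric acid 1. The two free ring positions of 2 are equivalent, so the only demand is to stop at monobromination.

9 ⇒ 8. The tertiary O–Si bond is cut to the commercial hydroxy ketone 8; the cap is needed for clean enolisation.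

## Other disconnections considered

Alternative 1: The cut is C2–C3. In the forward sense the seven-membered lactone A2 would be converted into its silyl ketene acetal (LiN(SiMe3)2, Me3SiCl) and would undergo an Ireland–Claisen [3,3] shift through the boat-like array that the ring enforces. This forms C2–C3, breaks the benzylic C–O bond and gives the acid A1, the (5S) centre of A2 being relayed suprafacially to (2S).
- In favour: the C–C bond formation is metal-free, the stereochemical transfer is geometrically constrained and starts from a benzylic carbinol that standard asymmetric methods can supply, and no crowded aryl halide has to react. In predictability of C2 this is the equal of the chosen plan.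
- Against: A1 contains neither the C5 methylene carbon nor the C4 oxygen. After the key step the carboxyl must become the tertiary alcohol, C4=C5 must be oxidised to a C4 carbinol and a C5 ketone, and C5 must be methylenated. C4 would have to be set trans to C2 on a flexible seven-membered ring without an evident control element. The arene must also carry the C9a oxygen from the start, so the symmetric acid cannot serve.
- Comparison: the mechanism is sound, but structurally it solves C2 only, and the way from A1 to the target is estimated at six to eight operations against three in the chosen plan.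

Alternative 2: The cut is C3–C4. In the forward sense a chiral triazolium-derived carbene would convert the aldehyde A4 into an acyl anion equivalent that adds to the β-carbon of the aryloxyacrylate; protonation of the resulting enolate sets C2 and gives the keto ester A3.
- In favour: this is the only plan in which ring closure and the enantio-determining event coincide and are catalytic, which is better than the chosen plan (stoichiometric chiral borane). C4 arrives oxidised, and C5 is benzylic and α to the ketone, hence ready for methylenation.
- Against: seven-membered Stetter closures lie outside the usual five- and six-membered cases. An arylacetaldehyde enolises and self-condenses under carbene and base. C2 would arise by protonation, not by C–C bond formation, which needs a specially tuned catalyst. A3 is a β-aryloxy ketone, so E1cB ring opening and C2 epimerisation would threaten each later basic step: methyl addition to the ester beside a ketone, methylenation, and a reduction that must come out 1,3-trans. The arene again needs its third oxygen beforehand.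
- Comparison: the step count could be about equal, but the mechanistic risk is concentrated in the key step and in the stability of its product, whereas the chosen plan sets each stereocentre by an established, separate operation.

Alternative 3: The cut is C4–C5. In the forward sense CrCl2 with catalytic NiCl2 would convert the α-aryl vinyl triflate of A6 into an alkenylchromium species that adds to the tethered aldehyde, giving the allylic alcohol A5.
- In favour: A5 has the C4 hydroxyl free and every other oxygen capped, so esterification can follow at once. This is one step shorter after the key step and is better than the chosen plan on this point. The methylene group is in place, and the nickel/chromium reaction tolerates silyl ethers.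
- Against: C4 is created during ring closure, and its configuration would rest on 1,3-induction from C2 through a forming seven-membered ring, for which no reliable model exists; an epimer mixture would have to be corrected by oxidation and reduction. The O1–C2 ether must be made beforehand at a neopentyl-like secondary carbon. A6 is a β-aryloxy aldehyde prone to elimination. The arene needs three differentiated oxygens, and divalent chromium is needed in large excess at high dilution.
- Comparison: structurally the product is the equal of 16 and overall step economy is roughly equal, but the chosen plan fixes both stereocentres in the open chain by predictable models and forms no stereocentre at ring closure.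

Key step: step 11

Assumption on the chemistry: in step 8 Ipc2BCl is taken as whichever enantiomer gives Re-face attack and the (5R)-aldol 12.

## Route

Step 1
Reactants: 1 3,5-dihydroxy-4-methylbenzoic acid
Product: 2 methyl 3,5-dihydroxy-4-methylbenzoate
Conditions: MeOH, H2SO4 (cat.), reflux
Reagents that add atoms: methanol, CO
Why: Fischer esterification driven by methanol as solvent; the phenols are inert, and the ester is needed for the later double methyl addition at the carbon that becomes C5.

Step 2
Reactants: 2 methyl 3,5-dihydroxy-4-methylbenzoate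
Product: 3 methyl 2-bromo-3,5-dihydroxy-4-methylbenzoate
Conditions: NBS (1.0 equiv), MeCN, −20 → 0 °C
Reagents that add atoms: N-bromosuccinimide, O=C1CCC(=O)N1Br
Why: Electrophilic aromatic bromination; the two free ring positions are equivalent (each ortho to one hydroxyl and para to the other), so one equivalent should give a single monobromide, and the first bromine, meta to the remaining position, deactivates it against a second substitution.

Step 3
Reactants: 3 methyl 2-bromo-3,5-dihydroxy-4-methylbenzoate
Product: 4 methyl 2-bromo-4-methyl-3,5-bis(triisopropylsilyloxy)benzoate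
Conditions: i-Pr3SiOTf (2.4 equiv), 2,6-lutidine, CH2Cl2, 0 °C → rt
Reagents that add atoms: triisopropylsilyl trifluoromethanesulfonate, CC(C)[Si](C(C)C)(C(C)C)OS(=O)(=O)C(F)(F)F
Why: Silyl triflate silylation of phenols; the triflate is reactive enough for the hydroxyl flanked by bromine and methyl, and aryl triisopropylsilyl ethers should withstand the Grignard reagent, carbonate at 80 °C and weak acid.

Step 4
Reactants: 4 methyl 2-bromo-4-methyl-3,5-bis(triisopropylsilyloxy)benzoate
Product: 5 2-[2-bromo-4-methyl-3,5-bis(triisopropylsilyloxy)phenyl]propan-2-ol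
Conditions: MeMgBr (3.5 equiv), THF, 0 °C → rt; aq. NH4Cl
Reagents that add atoms: methylmagnesium bromide, C[Mg]Br
Why: Double Grignard addition to an ester gives the tertiary benzylic alcohol; MeMgBr does not exchange with the aryl bromide and leaves the aryl silyl ethers alone.

Step 5
Reactants: 5 2-[2-bromo-4-methyl-3,5-bis(triisopropylsilyloxy)phenyl]propan-2-ol
Product: 6 2-bromo-4-methyl-1-(prop-1-en-2-yl)-3,5-bis(triisopropylsilyloxy)benzene
Conditions: Burgess reagent (1.5 equiv), toluene, 60 °C
Reagents that add atoms: none
Why: Burgess dehydration (syn elimination of the sulfamate ester) under neutral conditions; only the two methyl groups offer β-hydrogens, so the isopropenyl arene is the sole possible alkene, and acid-catalysed styrene dimerisation is avoided.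

Step 6
Reactants: 6 2-bromo-4-methyl-1-(prop-1-en-2-yl)-3,5-bis(triisopropylsilyloxy)benzene
Product: 7 2-[2-bromo-4-methyl-3,5-bis(triisopropylsilyloxy)phenyl]prop-2-enal
Conditions: SeO2 (1.5 equiv), 1,4-dioxane/H2O (30:1), 90 °C; used at once
Reagents that add atoms: selenium dioxide, O=[Se]=O
Why: Riley allylic oxidation (ene reaction, [2,3]-sigmatropic shift, then oxidation of the allylic alcohol) of the only allylic methyl group gives the 2-arylacrolein; the aryl methyl group is not allylic, and the ortho bromine twists the ring out of conjugation, which should temper polymerisation of the enal.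

Step 7
Reactants: 8 3-hydroxy-3-methylbutan-2-one
Product: 9 3-methyl-3-(triethylsilyloxy)butan-2-one
Conditions: Et3SiOTf (1.1 equiv), 2,6-lutidine, CH2Cl2, −78 → 0 °C
Reagents that add atoms: triethylsilyl trifluoromethanesulfonate, CC[Si](CC)(CC)OS(=O)(=O)C(F)(F)F
Why: Silyl triflate silylation of a tertiary alcohol at low temperature, faster than enol silylation of the ketone; the triethylsilyl ether blocks the hydroxyl during enolisation and is later removable with weak acid.

Step 8
Reactants: 9 3-methyl-3-(triethylsilyloxy)butan-2-one + 7 2-[2-bromo-4-methyl-3,5-bis(triisopropylsilyloxy)phenyl]prop-2-enal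
Product: 12 (5R)-6-[2-bromo-4-methyl-3,5-bis(triisopropylsilyloxy)phenyl]-5-hydroxy-2-methyl-2-(triethylsilyloxy)hept-6-en-3-one, via enol diisopinocampheylborinate 10 (not isolated), via boron aldolate 11 (not isolated)
Conditions: 9 (1.3 equiv), Ipc2BCl (1.4 equiv, the enantiomer that leads to 5R), Et3N, Et2O, 0 °C; then 7, −78 → −20 °C; H2O2, pH 7 buffer, MeOH, 0 °C
Reagents that add atoms: none
Why: Paterson asymmetric boron aldol; the ketone can enolise only at its methyl group, the enol borinate adds 1,2 to the enal through a cyclic transition state, and the isopinocampheyl ligands of the chosen reagent enantiomer should direct attack to the Re face of the aldehyde, which sets C4 as R [(5R) in 12].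

Step 9
Reactants: 12 (5R)-6-[2-bromo-4-methyl-3,5-bis(triisopropylsilyloxy)phenyl]-5-hydroxy-2-methyl-2-(triethylsilyloxy)hept-6-en-3-one
Product: 14 (3S,5R)-6-[2-bromo-4-methyl-3,5-bis(triisopropylsilyloxy)phenyl]-2-methyl-2-(triethylsilyloxy)hept-6-ene-3,5-diol, via diethylboron chelate 13 (not isolated)
Conditions: Et2BOMe (1.2 equiv), THF/MeOH (4:1), −78 °C; NaBH4, −78 °C; AcOH; MeOH azeotrope
Reagents that add atoms: none
Why: Narasaka–Prasad reduction; Et2BOMe locks the β-hydroxy ketone as a six-membered boron chelate and external hydride adds axially to its half-chair, which should give the syn-1,3-diol, so that C2 becomes S [(3S) in 14] under control of C4.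

Step 10
Reactants: 14 (3S,5R)-6-[2-bromo-4-methyl-3,5-bis(triisopropylsilyloxy)phenyl]-2-methyl-2-(triethylsilyloxy)hept-6-ene-3,5-diol
Product: 15 (3S,5R)-6-[2-bromo-4-methyl-3,5-bis(triisopropylsilyloxy)phenyl]-2-methyl-2,5-bis(triethylsilyloxy)hept-6-en-3-ol
Conditions: Et3SiCl (1.05 equiv), imidazole, CH2Cl2, −30 → 0 °C
Reagents that add atoms: chlorotriethylsilane, CC[Si](CC)(CC)Cl
Why: Kinetically site-selective silylation; the C4 hydroxyl is allylic and next to a planar sp2 carbon, whereas the C2 hydroxyl is neopentyl-like beside the quaternary carbon with its triethylsilyloxy group, so one equivalent of silyl chloride at low temperature should cap C4-O only.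

Step 11
Reactants: 15 (3S,5R)-6-[2-bromo-4-methyl-3,5-bis(triisopropylsilyloxy)phenyl]-2-methyl-2,5-bis(triethylsilyloxy)hept-6-en-3-ol
Product: 16 (2S,4R)-8-methyl-5-methylidene-4-(triethylsilyloxy)-2-[2-(triethylsilyloxy)propan-2-yl]-7,9-bis(triisopropylsilyloxy)-2,3,4,5-tetrahydro-1-benzoxepine
Conditions: Pd(OAc)2 (5 mol %), rac-2-(di-tert-butylphosphino)-1,1'-binaphthyl (7 mol %), Cs2CO3 (1.5 equiv), toluene (0.02 M), 80 °C
Reagents that add atoms: none
Why: Buchwald-type intramolecular aryl etherification: Pd(OAc)2 is reduced in the flask to a monophosphine complex of zerovalent palladium, which adds oxidatively to the C9a–Br bond; the C2 hydroxyl then binds to divalent palladium, Cs2CO3 removes its proton and bromide leaves, giving an eight-membered oxapalladacycle, and C–O reductive elimination forms O1–C9a. The closest known reaction type is the palladium-catalysed cyclisation of secondary alcohols onto tethered aryl bromides to five-, six- and seven-membered benzo-fused ethers with di-tert-butyl(biaryl)phosphines. The benzoxepine ring is closed in a formal 7-exo mode at the aromatic carbon, the replaced C–Br bond lying outside the new ring. No stereocentre is formed; C2 keeps its configuration because its C–O bond is never broken, and C4 is a spectator. The step needs reductive elimination to outrun β-hydride elimination of the secondary alkoxide, which would give the C2 ketone and the debrominated arene; the bulk of the ligand and the two ortho substituents of the aryl group both accelerate reductive elimination. It also needs site selectivity among three oxygens: C4-O, which would close a five-membered ring, and the tertiary oxygen are silylated, and insoluble carbonate in toluene keeps free alkoxide so low that silyl migration to C2-O is not expected. A Heck pathway is excluded because the alkene is attached directly to the ring, so insertion would form a three- or four-membered ring, and dilution disfavours intermolecular coupling.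

Step 12
Reactants: 16 (2S,4R)-8-methyl-5-methylidene-4-(triethylsilyloxy)-2-[2-(triethylsilyloxy)propan-2-yl]-7,9-bis(triisopropylsilyloxy)-2,3,4,5-tetrahydro-1-benzoxepine
Product: 17 (2S,4R)-2-(2-hydroxypropan-2-yl)-8-methyl-5-methylidene-7,9-bis(triisopropylsilyloxy)-2,3,4,5-tetrahydro-1-benzoxepin-4-ol
Conditions: PPTS (0.3 equiv), MeOH/CH2Cl2 (1:1), 0 °C → rt
Reagents that add atoms: none
Why: Acid-catalysed methanolysis of alkyl triethylsilyl ethers, which are orders of magnitude more acid-labile than aryl triisopropylsilyl ethers; pyridinium tosylate is too weak an acid to protonate the C5 methylene or to ionise the allylic C4–O bond.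

Step 13
Reactants: 17 (2S,4R)-2-(2-hydroxypropan-2-yl)-8-methyl-5-methylidene-7,9-bis(triisopropylsilyloxy)-2,3,4,5-tetrahydro-1-benzoxepin-4-ol + 18 angelic acid [(2Z)-2-methylbut-2-enoic acid]
Product: 20 (2S,4R)-2-(2-hydroxypropan-2-yl)-8-methyl-5-methylidene-7,9-bis(triisopropylsilyloxy)-2,3,4,5-tetrahydro-1-benzoxepin-4-yl (2Z)-2-methylbut-2-enoate, via mixed anhydride 19 (not isolated)
Conditions: 18, 2,4,6-trichlorobenzoyl chloride, Et3N, toluene, rt; then 17, toluene, 70 °C (no DMAP)
Reagents that add atoms: none
Why: Yamaguchi esterification through the 2,4,6-trichlorobenzoyl mixed anhydride; attack occurs at the less hindered angeloyl carbonyl, only the secondary C4 hydroxyl reacts (the tertiary one is too hindered and the phenols are silylated), and leaving out DMAP removes the conjugate-addition pathway that turns angelates into tiglates.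

Step 14
Reactants: 20 (2S,4R)-2-(2-hydroxypropan-2-yl)-8-methyl-5-methylidene-7,9-bis(triisopropylsilyloxy)-2,3,4,5-tetrahydro-1-benzoxepin-4-yl (2Z)-2-methylbut-2-enoate
Product: 21 (2S,4R)-7,9-dihydroxy-2-(2-hydroxypropan-2-yl)-8-methyl-5-methylidene-2,3,4,5-tetrahydro-1-benzoxepin-4-yl (2Z)-2-methylbut-2-enoate
Conditions: Bu4NF (2.5 equiv), AcOH (2.5 equiv), THF, 0 °C
Reagents that add atoms: none
Why: Fluoride cleavage of aryl silyl ethers, driven by the Si–F bond and the good phenoxide leaving group; acetic acid buffers the phenoxides so that the angelate should be neither hydrolysed nor isomerised, and no stereocentre is touched.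

## Compound list

1 | 3,5-dihydroxy-4-methylbenzoic acid | Cc1c(O)cc(C(=O)O)cc1O | starting material
2 | methyl 3,5-dihydroxy-4-methylbenzoate | COC(=O)c1cc(O)c(C)c(O)c1 | intermediate
3 | methyl 2-bromo-3,5-dihydroxy-4-methylbenzoate | COC(=O)c1cc(O)c(C)c(O)c1Br | intermediate
4 | methyl 2-bromo-4-methyl-3,5-bis(triisopropylsilyloxy)benzoate | COC(=O)c1cc(O[Si](C(C)C)(C(C)C)C(C)C)c(C)c(O[Si](C(C)C)(C(C)C)C(C)C)c1Br | intermediate
5 | 2-[2-bromo-4-methyl-3,5-bis(triisopropylsilyloxy)phenyl]propan-2-ol | CC(C)(O)c1cc(O[Si](C(C)C)(C(C)C)C(C)C)c(C)c(O[Si](C(C)C)(C(C)C)C(C)C)c1Br | intermediate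
6 | 2-bromo-4-methyl-1-(prop-1-en-2-yl)-3,5-bis(triisopropylsilyloxy)benzene | C=C(C)c1cc(O[Si](C(C)C)(C(C)C)C(C)C)c(C)c(O[Si](C(C)C)(C(C)C)C(C)C)c1Br | intermediate
7 | 2-[2-bromo-4-methyl-3,5-bis(triisopropylsilyloxy)phenyl]prop-2-enal | C=C(C=O)c1cc(O[Si](C(C)C)(C(C)C)C(C)C)c(C)c(O[Si](C(C)C)(C(C)C)C(C)C)c1Br | intermediate
8 | 3-hydroxy-3-methylbutan-2-one | CC(=O)C(C)(C)O | starting material
9 | 3-methyl-3-(triethylsilyloxy)butan-2-one | CC(=O)C(C)(C)O[Si](CC)(CC)CC | intermediate
10 | 3-methyl-3-(triethylsilyloxy)but-1-en-2-yl diisopinocampheylborinate (isopinocampheyl groups from one enantiomer of α-pinene, their stereocentres left unspecified in the SMILES of 10 and 11; not isolated) | C=C(OB(C1CC2CC(C1C)C2(C)C)C1CC2CC(C1C)C2(C)C)C(C)(C)O[Si](CC)(CC)CC | intermediate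
11 | O-diisopinocampheylboryl derivative of 12 at the C5 oxygen (boron aldolate; not isolated) | C=C(c1cc(O[Si](C(C)C)(C(C)C)C(C)C)c(C)c(O[Si](C(C)C)(C(C)C)C(C)C)c1Br)[C@H](OB(C1CC2CC(C1C)C2(C)C)C1CC2CC(C1C)C2(C)C)CC(=O)C(C)(C)O[Si](CC)(CC)CC | intermediate
12 | (5R)-6-[2-bromo-4-methyl-3,5-bis(triisopropylsilyloxy)phenyl]-5-hydroxy-2-methyl-2-(triethylsilyloxy)hept-6-en-3-one | C=C(c1cc(O[Si](C(C)C)(C(C)C)C(C)C)c(C)c(O[Si](C(C)C)(C(C)C)C(C)C)c1Br)[C@H](O)CC(=O)C(C)(C)O[Si](CC)(CC)CC | intermediate
13 | (5R)-6-[2-bromo-4-methyl-3,5-bis(triisopropylsilyloxy)phenyl]-5-(diethylboryloxy)-2-methyl-2-(triethylsilyloxy)hept-6-en-3-one (boron chelated by the ketone oxygen; not isolated) | C=C(c1cc(O[Si](C(C)C)(C(C)C)C(C)C)c(C)c(O[Si](C(C)C)(C(C)C)C(C)C)c1Br)[C@H](OB(CC)CC)CC(=O)C(C)(C)O[Si](CC)(CC)CC | intermediate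
14 | (3S,5R)-6-[2-bromo-4-methyl-3,5-bis(triisopropylsilyloxy)phenyl]-2-methyl-2-(triethylsilyloxy)hept-6-ene-3,5-diol | C=C(c1cc(O[Si](C(C)C)(C(C)C)C(C)C)c(C)c(O[Si](C(C)C)(C(C)C)C(C)C)c1Br)[C@H](O)C[C@H](O)C(C)(C)O[Si](CC)(CC)CC | intermediate
15 | (3S,5R)-6-[2-bromo-4-methyl-3,5-bis(triisopropylsilyloxy)phenyl]-2-methyl-2,5-bis(triethylsilyloxy)hept-6-en-3-ol | C=C(c1cc(O[Si](C(C)C)(C(C)C)C(C)C)c(C)c(O[Si](C(C)C)(C(C)C)C(C)C)c1Br)[C@H](O[Si](CC)(CC)CC)C[C@H](O)C(C)(C)O[Si](CC)(CC)CC | intermediate
16 | (2S,4R)-8-methyl-5-methylidene-4-(triethylsilyloxy)-2-[2-(triethylsilyloxy)propan-2-yl]-7,9-bis(triisopropylsilyloxy)-2,3,4,5-tetrahydro-1-benzoxepine | C=C1c2cc(O[Si](C(C)C)(C(C)C)C(C)C)c(C)c(O[Si](C(C)C)(C(C)C)C(C)C)c2O[C@H](C(C)(C)O[Si](CC)(CC)CC)C[C@H]1O[Si](CC)(CC)CC | intermediate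
17 | (2S,4R)-2-(2-hydroxypropan-2-yl)-8-methyl-5-methylidene-7,9-bis(triisopropylsilyloxy)-2,3,4,5-tetrahydro-1-benzoxepin-4-ol | C=C1c2cc(O[Si](C(C)C)(C(C)C)C(C)C)c(C)c(O[Si](C(C)C)(C(C)C)C(C)C)c2O[C@H](C(C)(C)O)C[C@H]1O | intermediate
18 | angelic acid [(2Z)-2-methylbut-2-enoic acid] | C/C=C(/C)C(=O)O | starting material
19 | (2Z)-2-methylbut-2-enoic 2,4,6-trichlorobenzoic anhydride (not isolated) | C/C=C(/C)C(=O)OC(=O)c1c(Cl)cc(Cl)cc1Cl | intermediate
20 | (2S,4R)-2-(2-hydroxypropan-2-yl)-8-methyl-5-methylidene-7,9-bis(triisopropylsilyloxy)-2,3,4,5-tetrahydro-1-benzoxepin-4-yl (2Z)-2-methylbut-2-enoate | C=C1c2cc(O[Si](C(C)C)(C(C)C)C(C)C)c(C)c(O[Si](C(C)C)(C(C)C)C(C)C)c2O[C@H](C(C)(C)O)C[C@H]1OC(=O)/C(C)=C\C | intermediate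
21 | (2S,4R)-7,9-dihydroxy-2-(2-hydroxypropan-2-yl)-8-methyl-5-methylidene-2,3,4,5-tetrahydro-1-benzoxepin-4-yl (2Z)-2-methylbut-2-enoate | C=C1c2cc(O)c(C)c(O)c2O[C@H](C(C)(C)O)C[C@H]1OC(=O)/C(C)=C\C | target

## Step count and least certain steps

Total step count: 14. Longest linear sequence: 13 steps (steps 1 to 6, then 8 to 14); step 7 is the only step outside it.

Step 11 (key step). Most likely to go wrong: oxidative addition that is too slow at a bromide flanked by a silyloxy group and a branched carbon on an electron-rich ring, and β-hydride elimination from the palladium alkoxide outrunning C–O bond formation, so that reduction of the C–Br bond takes over. A base-promoted silyl shift from C4-O to C2-O followed by five-membered ring closure is a lesser risk. Fallback (sets out from 15, returns at 16): aromatic Finkelstein exchange (CuI, NaI, trans-N,N'-dimethylcyclohexane-1,2-diamine, dioxane, 110 °C) would give the aryl iodide (3S,5R)-6-[2-iodo-4-methyl-3,5-bis(triisopropylsilyloxy)phenyl]-2-methyl-2,5-bis(triethylsilyloxy)hept-6-en-3-ol F1. An Ullmann-type ring closure of F1 with CuI, 3,4,7,8-tetramethyl-1,10-phenanthroline and Cs2CO3 in toluene at 110 °C would then give 16. An alkoxide of monovalent copper has no easy β-hydride pathway, so the main failure mode of the palladium cycle is removed.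

Step 8. Most likely to go wrong: poor facial selectivity, because the tertiary alkyl group of the ketone crowds the isopinocampheyl ligands, and slow addition to the hindered enal. Fallback (sets out from 9, returns at 12): 9 would be converted with LiN(i-Pr)2 and Me3SiCl (THF, −78 °C) into the enol silane triethyl{[2-methyl-3-(trimethylsilyloxy)but-3-en-2-yl]oxy}silane F2. F2 would be added to 7 in a Mukaiyama aldol under SiCl4 activated by a catalytic chiral bisphosphoramide Lewis base (CH2Cl2, −78 °C), using the catalyst antipode that gives Re-face attack; aqueous work-up gives 12. This open-transition-state aldol is of a type that accepts bulky methyl ketone enol silanes and conjugated aldehydes.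

Step 6. Most likely to go wrong: oxidation stopping at the allylic alcohol, or loss of the enal by polymerisation and hetero-Diels–Alder dimerisation at 90 °C. Fallback (sets out from 4, returns at 7):
- i-Bu2AlH (CH2Cl2, −78 → 0 °C) would reduce 4 to [2-bromo-4-methyl-3,5-bis(triisopropylsilyloxy)phenyl]methanol F3.
- MnO2 would oxidise it to 2-bromo-4-methyl-3,5-bis(triisopropylsilyloxy)benzaldehyde F4.
- A Wittig reaction with Ph3P=CHOMe (from the phosphonium chloride and KOt-Bu, THF, 0 °C) would give the enol ether 2-bromo-1-(2-methoxyethenyl)-4-methyl-3,5-bis(triisopropylsilyloxy)benzene F5 as an E/Z mixture.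
- Hydrolysis (aq. HCl, THF, rt) would give 2-[2-bromo-4-methyl-3,5-bis(triisopropylsilyloxy)phenyl]acetaldehyde F6.
- α-Methylenation of F6 with aqueous formaldehyde and catalytic pyrrolidine/propanoic acid (i-PrOH, 45 °C) would give 7 under conditions far milder than SeO2 at 90 °C.

Step 10. Most likely to go wrong: loss of site selectivity, with silylation of the C2 hydroxyl or of both hydroxyls. Fallback (sets out from 12, returns at 15): silylation of 12 (Et3SiCl, imidazole, DMF, 0 °C) would give (5R)-6-[2-bromo-4-methyl-3,5-bis(triisopropylsilyloxy)phenyl]-2-methyl-2,5-bis(triethylsilyloxy)hept-6-en-3-one F7, in which C4-O is capped before the C2 hydroxyl exists. Reagent-controlled reduction of F7 with (R)-2-methyl-CBS-oxazaborolidine and catecholborane (toluene, −78 → −40 °C), the tertiary alkyl group acting as the large substituent, would then give 15 directly.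

Step 13. Most likely to go wrong: Z to E isomerisation of the acyl unit during activation or on heating, and sluggish acylation of the hindered allylic hydroxyl. Fallback (sets out from 17, returns at 20): 17 would be esterified (DCC, DMAP, CH2Cl2, 0 °C) with 2-[bis(2,2,2-trifluoroethoxy)phosphoryl]propanoic acid to give (2S,4R)-2-(2-hydroxypropan-2-yl)-8-methyl-5-methylidene-7,9-bis(triisopropylsilyloxy)-2,3,4,5-tetrahydro-1-benzoxepin-4-yl 2-[bis(2,2,2-trifluoroethoxy)phosphoryl]propanoate F8 (epimers at the phosphonate carbon). A Still–Gennari olefination of F8 with acetaldehyde (KN(SiMe3)2, 18-crown-6, THF, −78 °C) would build the Z-trisubstituted alkene on the substrate and give 20.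

## Further compounds

F1 | step 11 | (3S,5R)-6-[2-iodo-4-methyl-3,5-bis(triisopropylsilyloxy)phenyl]-2-methyl-2,5-bis(triethylsilyloxy)hept-6-en-3-ol | C=C(c1cc(O[Si](C(C)C)(C(C)C)C(C)C)c(C)c(O[Si](C(C)C)(C(C)C)C(C)C)c1I)[C@H](O[Si](CC)(CC)CC)C[C@H](O)C(C)(C)O[Si](CC)(CC)CC
F2 | step 8 | triethyl{[2-methyl-3-(trimethylsilyloxy)but-3-en-2-yl]oxy}silane | C=C(O[Si](C)(C)C)C(C)(C)O[Si](CC)(CC)CC
F3 | step 6 | [2-bromo-4-methyl-3,5-bis(triisopropylsilyloxy)phenyl]methanol | OCc1cc(O[Si](C(C)C)(C(C)C)C(C)C)c(C)c(O[Si](C(C)C)(C(C)C)C(C)C)c1Br
F4 | step 6 | 2-bromo-4-methyl-3,5-bis(triisopropylsilyloxy)benzaldehyde | O=Cc1cc(O[Si](C(C)C)(C(C)C)C(C)C)c(C)c(O[Si](C(C)C)(C(C)C)C(C)C)c1Br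
F5 | step 6 | 2-bromo-1-(2-methoxyethenyl)-4-methyl-3,5-bis(triisopropylsilyloxy)benzene (E/Z mixture) | COC=Cc1cc(O[Si](C(C)C)(C(C)C)C(C)C)c(C)c(O[Si](C(C)C)(C(C)C)C(C)C)c1Br
F6 | step 6 | 2-[2-bromo-4-methyl-3,5-bis(triisopropylsilyloxy)phenyl]acetaldehyde | O=CCc1cc(O[Si](C(C)C)(C(C)C)C(C)C)c(C)c(O[Si](C(C)C)(C(C)C)C(C)C)c1Br
F7 | step 10 | (5R)-6-[2-bromo-4-methyl-3,5-bis(triisopropylsilyloxy)phenyl]-2-methyl-2,5-bis(triethylsilyloxy)hept-6-en-3-one | C=C(c1cc(O[Si](C(C)C)(C(C)C)C(C)C)c(C)c(O[Si](C(C)C)(C(C)C)C(C)C)c1Br)[C@H](O[Si](CC)(CC)CC)CC(=O)C(C)(C)O[Si](CC)(CC)CC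
F8 | step 13 | (2S,4R)-2-(2-hydroxypropan-2-yl)-8-methyl-5-methylidene-7,9-bis(triisopropylsilyloxy)-2,3,4,5-tetrahydro-1-benzoxepin-4-yl 2-[bis(2,2,2-trifluoroethoxy)phosphoryl]propanoate | C=C1c2cc(O[Si](C(C)C)(C(C)C)C(C)C)c(C)c(O[Si](C(C)C)(C(C)C)C(C)C)c2O[C@H](C(C)(C)O)C[C@H]1OC(=O)C(C)P(=O)(OCC(F)(F)F)OCC(F)(F)F
A1 | alternative 1 | (2S)-7,9-bis(tert-butyldimethylsilyloxy)-8-methyl-2,3-dihydro-1-benzoxepine-2-carboxylic acid | OC(=O)[C@@H]1CC=Cc2cc(O[Si](C)(C)C(C)(C)C)c(C)c(O[Si](C)(C)C(C)(C)C)c2O1
A2 | alternative 1 | (5S)-7,9-bis(tert-butyldimethylsilyloxy)-5-ethenyl-8-methyl-5H-1,4-benzodioxepin-3(2H)-one | C=C[C@@H]1OC(=O)COc2c(O[Si](C)(C)C(C)(C)C)c(C)c(O[Si](C)(C)C(C)(C)C)cc21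
A3 | alternative 2 | methyl (2S)-7,9-bis(tert-butyldimethylsilyloxy)-8-methyl-4-oxo-2,3,4,5-tetrahydro-1-benzoxepine-2-carboxylate | COC(=O)[C@@H]1CC(=O)Cc2cc(O[Si](C)(C)C(C)(C)C)c(C)c(O[Si](C)(C)C(C)(C)C)c2O1
A4 | alternative 2 | methyl 2-[2,4-bis(tert-butyldimethylsilyloxy)-3-methyl-6-(2-oxoethyl)phenoxy]prop-2-enoate | C=C(Oc1c(CC=O)cc(O[Si](C)(C)C(C)(C)C)c(C)c1O[Si](C)(C)C(C)(C)C)C(=O)OC
A5 | alternative 3 | (2S,4R)-7,9-bis(tert-butyldimethylsilyloxy)-8-methyl-5-methylidene-2-[2-(triethylsilyloxy)propan-2-yl]-2,3,4,5-tetrahydro-1-benzoxepin-4-ol | C=C1c2cc(O[Si](C)(C)C(C)(C)C)c(C)c(O[Si](C)(C)C(C)(C)C)c2O[C@H](C(C)(C)O[Si](CC)(CC)CC)C[C@H]1O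
A6 | alternative 3 | 1-{3,5-bis(tert-butyldimethylsilyloxy)-4-methyl-2-[(3S)-2-methyl-5-oxo-2-(triethylsilyloxy)pentan-3-yloxy]phenyl}ethenyl trifluoromethanesulfonate | C=C(OS(=O)(=O)C(F)(F)F)c1cc(O[Si](C)(C)C(C)(C)C)c(C)c(O[Si](C)(C)C(C)(C)C)c1O[C@H](C(C)(C)O[Si](CC)(CC)CC)CC=O
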